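## Analysis of the target

The target (27) is an enolised bicyclo[3.3.1]nonane-2,4,9-trione of the type B polyprenylated acylphloroglucinol family, numbered here with C1 as the bridgehead next to C8, ring A as C1–C2–C3–C4–C5–C9 (3,4-dihydroxybenzoyl on C3) and ring B as C1–C8–C7–C6–C5–C9 (C9 the bridging ketone); aromatic precursors are numbered by the carbons they become, and O2, O4 and O9 are the oxygens on C2, C4 and C9. There are four stereocentres: C1 and C5 are quaternary bridgeheads, each with a prenyl group, and they fix each other through the bicycle. C8 is quaternary, with its methyl group equatorial and its 4-methylpent-3-enyl chain axial on the C9 side of a chair ring B, and C7 carries its prenyl group endo, on the ring A side and trans to the C8 chain; in the drawn tautomer this is 1S,5S,7S,8R. Sensitive groups are the catechol (oxidation), the acidic, chelating enol-triketone, and four trisubstituted alkenes that cyclise onto the enol oxygen under acid. The difficulties are the C1–C8 bond between two quaternary carbons, the endo (less stable) placement at C7, and the need for one enantiomer. The strategy rests on C5: it is a quaternary carbon between the C4 and C9 carbonyl groups and is bonded to the C6 methylene. That bond can form when an oxidised C5 enolate is captured by the terminal carbon of an alkene held on C8, with ring A taken intact from an acylphloroglucinol.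

## Retrosynthetic reasoning

**27 ⇒ 26.** Only O–Si and O–C(acetal) bonds are cut. The catechol is carried as two silyl ethers and the ring A enol as a fluoride-labile acetal ether, so one fluoride treatment ends the synthesis without acid, which the prenyl/enol pairs would not tolerate.

**26 ⇒ 25 ⇒ 23 + 24.** The C7 prenyl group is cut between its CH2 and its alkenyl carbon. This leaves a C7 exocyclic methylene (23) and the alkenyl bromide 24. Forward, a hindered dialkylborane must add to the methylene from the open exo face, so that hydrogen arrives exo and the boron-bearing CH2 of the adduct 25 ends endo; an alkyl Suzuki–Miyaura coupling with 24 then completes the prenyl group. Cutting here puts the C7 stereocentre under the control of the finished bicycle and makes it non-epimerisable. 23 is the enol-protected form of 22.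

**22 ⇒ 21 (key disconnection).** The C5–C6 bond is cut. C5 is the α-carbon of a 1,3-dicarbonyl unit and C6 becomes the terminal carbon of an allylsilane on C8. Cutting here, and not at C1–C8, leaves ring A as a dearomatised acylphloroglucinol with every ring A carbon and oxygen in place. Forward, the C5 enolate must be oxidised selectively, add 6-endo to C6, and the silicon must place the new alkene exocyclic at C7.

**21 ⇒ 20 ⇒ 19.** The C1–C8 bond joins two quaternary carbons, so it is cut as a [3,3] shift from the aryl allyl ether 19. The ether oxygen sits on C9, whose two ortho carbons (C1, C5) are equivalent and both carry prenyl, so regiochemistry is not an issue. The alkene geometry of the allyl unit is translated into the C1/C8 relative configuration. The product is racemic (20) and is resolved to 21. No allylic stereocentre is available for chirality transfer, because the ether carbon becomes the terminal CH2.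

**19 ⇒ 18 + 8.** The ether C–O bond is cut (Mitsunobu). The para hydroxyl of 18 is the most acidic and is not hydrogen-bonded to the ketone, and direct use of alcohol 8 avoids an ionisable allylic halide.

**18 ⇒ 17 ⇒ 16 + 2; 16 ⇒ 15 ⇒ 14 + 13; 14 ⇒ 10.** The two prenyl groups are cut from the ring carbons one after the other: C-alkylation of 16 with 2 passes through the monoprenyl compound 17, which takes up a second equivalent of 2 in the same flask. The aryl–carbonyl bond is cut to the aryllithium 14 (from 10) and the acid chloride 13, because a Lewis-acid acylation would not tolerate the catechol silyl ethers. 10 comes from phloroglucinol 9, and 13 from 3,4-dihydroxybenzoic acid 11 via 12.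

**8 ⇒ 7 ⇒ 6 ⇒ 5 ⇒ 3 ⇒ 1 + 2 (+ 4).** The tetrasubstituted alkene is cut at its methyl group. A chelated β-keto ester enolate (from 5) gives the enol triflate 6 with oxygen cis to the ester, and a stereoretentive methyl coupling gives 7; reduction gives 8. 5 arises from 3 by α-alkylation with 4, and 3 from the dianion of 1 and 2.

## Alternatives that were turned down

Alternative 1: sulfonium ylide [2,3] shift forging C1–C8.
- Disconnection and key step: C1–C8 is cut in a monocyclic ring B. A carbenoid at C1, generated from a diazo β-keto ester with Rh2(OAc)4, would be captured by the sulfur of a tethered allylic sulfide, and the cyclic ylide would rearrange [2,3] to the cyclohexanone A1.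
- For: the most congested bond forms at low temperature and irreversibly, and C7 can come from the chiral pool. On making C1–C8 it is stronger than the chosen route, whose [3,3] product is thermally fragile and must be resolved.
- Against: A1 carries a vinyl group where the homoprenyl chain must be, and a phenylthio and an ester group on C1 where the prenyl group and ring A must be. Removing sulfur, alkylating a neopentyl quaternary carbon, and building C2–C3–C4 and the C5 quaternary centre would take well over ten further steps. The carbenoid may also cyclopropanate the prenyl alkene.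
- Comparison: the chosen route has ring A, the aroyl group and all prenyl carbons in place at the key step and needs three steps after it.

Alternative 2: gold-triggered 6-endo closure onto an ethoxy ynone.
- Disconnection and key step: C4–C5 of ring A is cut. A C5=C9 silyl enol ether would attack the alkyne of an ethoxyethynyl ketone on C1, activated by a monovalent gold catalyst such as Ph3PAuNTf2, to give A2.
- For: this ring A closure is well established for these cores. All four stereocentres are set on a cyclohexanone, where C7 and C8 are controlled by ring conformation. On stereochemical security it is stronger than the chosen route.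
- Against: the cyclisation substrate is a fully substituted cyclohexanone with C1, C8 and C5 quaternary, which needs a long linear sequence. The alkyne activation must compete with four tethered trisubstituted alkenes (enyne pathways). C3 aroylation with a protected catechol donor is still to come after A2.
- Comparison: the chosen route is much shorter, because phloroglucinol supplies ring A and the aroyl group at the start.

Alternative 3: dearomative (3+3) annulation with acetoxymethyl geranial.
- Disconnection and key step: both C5–C6 and C1–C8 are cut. The anion of 18 would be alkylated at C5 by the acetoxymethyl carbon of the enal A3, and C1 would then add to the β-carbon to give the aldehyde A4.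
- For: it uses the same arene 18, builds the whole core in one polar step, needs no oxidation, and never passes through a fragile 1,5-diene. In step count to the core it is stronger than the chosen route.
- Against: the C1–C8 bond is made by a reversible Michael addition to a β,β-dialkyl enal, so the C8 configuration depends on an enal geometry that can scramble. The C7 formyl group is epimerisable towards the exo isomer. Turning CHO into prenyl needs a one-carbon homologation and an olefination on an acidic triketone.
- Comparison: the chosen route fixes C8 stereospecifically before ring closure, sets C7 irreversibly on the finished bicycle, and converts the C7 methylene to prenyl in one step.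

Key step: step 15

Remarks on the chemistry: 20 is a racemate and is written as its two enantiomers joined by a dot. The acetal group of 23, 25 and 26 is drawn on O4; the O2 regioisomer, if it forms, should behave in the same way and converge at 27.

## Route

Step 1
Reactants: 1 ethyl acetoacetate; 2 prenyl bromide (1-bromo-3-methylbut-2-ene)
Product: 3 ethyl 7-methyl-3-oxooct-6-enoate
Conditions: NaH, THF, 0 °C; n-BuLi, 0 °C; then 2, 0 °C to rt; 1 M HCl
Reagents that add atoms: none
Why: γ-Alkylation of the acetoacetate dianion; the more basic terminal carbanion should react with the allylic bromide at its primary carbon.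

Step 2
Reactants: 3 ethyl 7-methyl-3-oxooct-6-enoate; 4 (iodomethyl)trimethylsilane
Product: 5 ethyl 7-methyl-3-oxo-2-[(trimethylsilyl)methyl]oct-6-enoate (racemic at C2, which is destroyed in step 3)
Conditions: NaH, DMF, 0 °C; then 4, 60 °C
Reagents that add atoms: none
Why: α-Alkylation of a β-keto ester enolate; the α-silyl iodide is a slow but clean SN2 partner and the single remaining α-hydrogen limits over-alkylation.

Step 3
Reactants: 5 ethyl 7-methyl-3-oxo-2-[(trimethylsilyl)methyl]oct-6-enoate
Product: 6 ethyl (2E)-7-methyl-3-(trifluoromethylsulfonyloxy)-2-[(trimethylsilyl)methyl]octa-2,6-dienoate (triflate oxygen cis to the ester)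
Conditions: NaH, Et2O, 0 °C; then Tf2O, -78 to 0 °C
Reagents that add atoms: trifluoromethanesulfonic anhydride, O=S(=O)(OS(=O)(=O)C(F)(F)F)C(F)(F)F
Why: O-Sulfonylation of a chelated sodium enolate; in a non-coordinating solvent sodium bridges the enolate oxygen and the ester carbonyl, so the triflate should end cis to the ester.

Step 4
Reactants: 6 ethyl (2E)-7-methyl-3-(trifluoromethylsulfonyloxy)-2-[(trimethylsilyl)methyl]octa-2,6-dienoate
Product: 7 ethyl (2Z)-3,7-dimethyl-2-[(trimethylsilyl)methyl]octa-2,6-dienoate (3-methyl cis to the ester; homoprenyl cis to CH2SiMe3)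
Conditions: MeMgBr, Fe(acac)3 (5 mol %), THF/NMP, -30 °C
Reagents that add atoms: methylmagnesium bromide, C[Mg]Br
Why: Iron-catalysed Kumada-type cross-coupling of an enol triflate; it proceeds with retention of alkene geometry and is fast enough at low temperature to spare the ester.

Step 5
Reactants: 7 ethyl (2Z)-3,7-dimethyl-2-[(trimethylsilyl)methyl]octa-2,6-dienoate
Product: 8 (2Z)-3,7-dimethyl-2-[(trimethylsilyl)methyl]octa-2,6-dien-1-ol (3-methyl cis to CH2OH)
Conditions: i-Bu2AlH, CH2Cl2, -78 to 0 °C; aq. potassium sodium tartrate
Reagents that add atoms: none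
Why: 1,2-Reduction of a conjugated ester to the allylic alcohol; the neutral tartrate work-up avoids protodesilylation or ionisation of the allylsilane alcohol.

Step 6
Reactants: 9 phloroglucinol
Product: 10 1,3,5-tris(methoxymethoxy)benzene
Conditions: NaH, DMF, 0 °C; MeOCH2Cl, 0 °C to rt
Reagents that add atoms: chloromethyl methyl ether, COCCl
Why: Williamson O-alkylation; the hard chloromethyl ether reacts at oxygen and not at ring carbon, and the acetal groups later direct lithiation.

Step 7
Reactants: 11 3,4-dihydroxybenzoic acid
Product: 12 tert-butyldimethylsilyl 3,4-bis(tert-butyldimethylsilyloxy)benzoate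
Conditions: t-BuMe2SiCl, imidazole, DMF, rt
Reagents that add atoms: tert-butyldimethylsilyl chloride, CC(C)(C)[Si](C)(C)Cl
Why: Exhaustive silylation of the two phenols and the acid; the silyl ester is the handle for neutral acid chloride formation.

Step 8
Reactants: 12 tert-butyldimethylsilyl 3,4-bis(tert-butyldimethylsilyloxy)benzoate
Product: 13 3,4-bis(tert-butyldimethylsilyloxy)benzoyl chloride
Conditions: (COCl)2, DMF (cat.), CH2Cl2, 0 °C to rt
Reagents that add atoms: oxalyl chloride, ClC(=O)C(Cl)=O
Why: Conversion of a silyl ester into the acid chloride by the Vilsmeier chloride; no HCl is released, so the aryl silyl ethers should survive.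

Step 9
Reactants: 10 1,3,5-tris(methoxymethoxy)benzene; 13 3,4-bis(tert-butyldimethylsilyloxy)benzoyl chloride
Product: 15 [3,4-bis(tert-butyldimethylsilyloxy)phenyl][2,4,6-tris(methoxymethoxy)phenyl]methanone, via 2,4,6-tris(methoxymethoxy)phenyllithium 14 (not isolated)
Conditions: 10, n-BuLi, THF, 0 °C; then cannulated into 13, THF, -78 °C
Reagents that add atoms: n-butyllithium, CCCC[Li] (lithium retained only in 14)
Why: Directed ortho-lithiation between two acetal oxygens followed by acylation; inverse addition and the two ortho substituents of the product ketone should stop a second addition.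

Step 10
Reactants: 15 [3,4-bis(tert-butyldimethylsilyloxy)phenyl][2,4,6-tris(methoxymethoxy)phenyl]methanone
Product: 16 [3,4-bis(tert-butyldimethylsilyloxy)phenyl](2,4,6-trihydroxyphenyl)methanone
Conditions: ZnBr2, n-PrSH, CH2Cl2, 0 °C to rt
Reagents that add atoms: none
Why: Lewis-acid-assisted transacetalisation of the methoxymethyl ethers onto the thiol; these mild, non-protic conditions should leave the aryl silyl ethers intact.

Step 11
Reactants: 16 [3,4-bis(tert-butyldimethylsilyloxy)phenyl](2,4,6-trihydroxyphenyl)methanone; 2 prenyl bromide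
Product: 18 [3,4-bis(tert-butyldimethylsilyloxy)phenyl][2,4,6-trihydroxy-3,5-bis(3-methylbut-2-enyl)phenyl]methanone, via mono-C-prenylated ketone 17 (not isolated)
Conditions: 2 (2.1 equiv in all), DBU (2.2 equiv), THF, 0 °C to rt
Reagents that add atoms: prenyl bromide (the second equivalent of 2), CC(C)=CCBr
Why: Base-mediated C-alkylation of the acylphloroglucinol, run twice in one flask: the first equivalent of 2 gives 17 at one free ring carbon and the second equivalent alkylates the remaining free ring carbon, so that both C1 and C5 carry prenyl; the anhydrous amidine base is chosen because hydroxide would cleave the aryl silyl ethers.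

Step 12
Reactants: 18 [3,4-bis(tert-butyldimethylsilyloxy)phenyl][2,4,6-trihydroxy-3,5-bis(3-methylbut-2-enyl)phenyl]methanone; 8 (2Z)-3,7-dimethyl-2-[(trimethylsilyl)methyl]octa-2,6-dien-1-ol
Product: 19 [3,4-bis(tert-butyldimethylsilyloxy)phenyl]{4-[(2Z)-3,7-dimethyl-2-[(trimethylsilyl)methyl]octa-2,6-dienyloxy]-2,6-dihydroxy-3,5-bis(3-methylbut-2-enyl)phenyl}methanone (ether on O9)
Conditions: PPh3, DIAD, toluene, 0 °C to rt
Reagents that add atoms: none
Why: Mitsunobu etherification at the most acidic hydroxyl, the one para to the ketone; the two ortho hydroxyls are hydrogen-bonded to the carbonyl, and an ortho ether, if formed, would rearrange in step 13 onto the same prenyl-bearing carbon and give the same enolised triketone.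

Step 13
Reactants: 19 [3,4-bis(tert-butyldimethylsilyloxy)phenyl]{4-[(2Z)-3,7-dimethyl-2-[(trimethylsilyl)methyl]octa-2,6-dienyloxy]-2,6-dihydroxy-3,5-bis(3-methylbut-2-enyl)phenyl}methanone
Product: 20 racemic 4-[3,4-bis(tert-butyldimethylsilyloxy)benzoyl]-3,5-dihydroxy-2,6-bis(3-methylbut-2-enyl)-6-[3,7-dimethyl-2-(trimethylsilylmethyl)octa-1,6-dien-3-yl]cyclohexa-2,4-dien-1-one (relative configuration of 21)
Conditions: Eu(fod)3 (10-20 mol %), CHCl3, 40-45 °C, dark; chromatography at 0 °C
Reagents that add atoms: none
Why: Aromatic Claisen rearrangement onto a substituted ortho carbon, which cannot re-aromatise and stays as the enolised triketone; both ortho carbons are equivalent, so the racemate forms. In the chair transition state the ring prenyl group and the alkene methyl (cis to the OCH2 carbon) are axial and the homoprenyl chain equatorial, which should give the C1/C8 relative configuration of 21. The mild europium catalysis keeps the temperature low, because the product is a 1,5-diene that can move on by Cope rearrangement.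

Step 14
Reactants: 20 racemic 4-[3,4-bis(tert-butyldimethylsilyloxy)benzoyl]-3,5-dihydroxy-2,6-bis(3-methylbut-2-enyl)-6-[3,7-dimethyl-2-(trimethylsilylmethyl)octa-1,6-dien-3-yl]cyclohexa-2,4-dien-1-one
Product: 21 4-[3,4-bis(tert-butyldimethylsilyloxy)benzoyl]-3,5-dihydroxy-2,6-bis(3-methylbut-2-enyl)-6-[3,7-dimethyl-2-(trimethylsilylmethyl)octa-1,6-dien-3-yl]cyclohexa-2,4-dien-1-one, single enantiomer with skeletal C1 and C8 configured as in 27
Conditions: preparative SFC on amylose tris(3,5-dimethylphenylcarbamate), CO2/MeOH, 15 °C
Reagents that add atoms: none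
Why: Resolution of enantiomers by chromatography on a chiral stationary phase, done cold and quickly because of the Cope-labile 1,5-diene; the absolute configuration would be assigned by anomalous-dispersion crystallography of a derivative or by correlation at 27.

Step 15
Reactants: 21 dearomatised aroylphloroglucinol with prenyl and the C8(methyl)(homoprenyl)–C(=CH2)–CH2SiMe3 chain on C1
Product: 22 (1S,5S,8R)-3-[3,4-bis(tert-butyldimethylsilyloxy)benzoyl]-4-hydroxy-8-methyl-7-methylidene-1,5-bis(3-methylbut-2-enyl)-8-(4-methylpent-3-enyl)bicyclo[3.3.1]non-3-ene-2,9-dione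
Conditions: undivided cell, reticulated vitreous carbon anode, Pt cathode, constant current (about 2.2 F per mol), LiClO4 (0.1 M), 2,6-lutidine, MeOH/CH2Cl2 1:4, 0 °C
Reagents that add atoms: none
Why: The lutidine-buffered medium holds 21 as its enolate, which is far more easily oxidised than the trisubstituted alkenes, the allylsilane or the silylated catechol, so the anode should remove one electron from it alone and give a radical delocalised over C3, C5 and the oxygens. The C5 terminus adds to the unsubstituted terminal carbon C6 of the allylsilane on C8, closing ring B in 6-endo-trig mode and giving a tertiary β-silyl radical at C7; a second electron transfer gives the β-silyl cation, which loses Me3Si+ to methanol and leaves the exocyclic C7 methylene, so silicon fixes the alkene position. The closest known reaction type is the anodic, or Mn(OAc)3-mediated, oxidative cyclisation of 1,3-dicarbonyl enols and enolates onto allylsilanes and 1,1-disubstituted alkenes, which is also known on dearomatised acylphloroglucinols. The only new stereocentre, C5, is controlled by the C1–C8 tether: C6 can reach C5 only on the ring face that carries the C8 chain, which makes C1 and C5 the cis-bridged bridgeheads and turns the C5 prenyl group outward. The step needs C5 and not C3 to react; attack through C3 would build a carbon with three acyl groups and break the chelated aroyl-enol, whereas C5 is an ordinary 2-alkyl-1,3-dicarbonyl radical site. It also needs the allylsilane to win over 5-exo attack on the C1 prenyl alkene; the allylsilane offers an unhindered CH2 terminus, a raised HOMO and a strain-free chair-like closure, while the prenyl path leads to a bicyclo[3.2.1] ring. The low temperature keeps the 1,5-diene of 21 from Cope rearrangement before it is oxidised.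

Step 16
Reactants: 22 7-methylidene bicyclic enol
Product: 23 3-[3,4-bis(tert-butyldimethylsilyloxy)benzoyl]-8-methyl-7-methylidene-1,5-bis(3-methylbut-2-enyl)-8-(4-methylpent-3-enyl)-4-{[2-(trimethylsilyl)ethoxy]methoxy}bicyclo[3.3.1]non-3-ene-2,9-dione (C1, C5 and C8 as in 22)
Conditions: Me3SiCH2CH2OCH2Cl, i-Pr2NEt, CH2Cl2, 0 °C to rt
Reagents that add atoms: 2-(trimethylsilyl)ethoxymethyl chloride, C[Si](C)(C)CCOCCl
Why: O-Alkylation of the vinylogous acid by a chloromethyl ether; this removes the acidic, boron-chelating enol before hydroboration and gives an ether that fluoride removes together with the aryl silyl groups.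

Step 17
Reactants: 23 protected 7-methylidene bicycle; 24 1-bromo-2-methylpropene
Product: 26 3-[3,4-bis(tert-butyldimethylsilyloxy)benzoyl]-8-methyl-1,5,7-tris(3-methylbut-2-enyl)-8-(4-methylpent-3-enyl)-4-{[2-(trimethylsilyl)ethoxy]methoxy}bicyclo[3.3.1]non-3-ene-2,9-dione (C1, C5, C7 and C8 as in 27; C7 prenyl endo), via 7-endo-(9-borabicyclononylmethyl) adduct 25 (not isolated)
Conditions: 9-BBN-H, THF, 0 °C to rt; then 24, Pd(dppf)Cl2 (5 mol %), AsPh3, aq. K3PO4, DMF, rt to 45 °C
Reagents that add atoms: 9-borabicyclo[3.3.1]nonane, B1C2CCCC1CCC2 (boron retained only in 25)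
Why: Anti-Markovnikov hydroboration followed by B-alkyl Suzuki–Miyaura coupling; the hindered borane should select the 1,1-disubstituted alkene over the trisubstituted ones and the hindered ketones. The endo face of the C7 methylene is blocked by ring A, so hydrogen should be delivered from the exo face, placing the CH2B group, and hence the prenyl group, endo at C7.

Step 18
Reactants: 26 fully protected target
Product: 27 (1S,5S,7S,8R)-3-(3,4-dihydroxybenzoyl)-4-hydroxy-8-methyl-1,5,7-tris(3-methylbut-2-enyl)-8-(4-methylpent-3-enyl)bicyclo[3.3.1]non-3-ene-2,9-dione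
Conditions: Bu4NF, AcOH, THF, 0 °C to rt, argon
Reagents that add atoms: none
Why: Fluoride-induced desilylation of the two aryl silyl ethers and fragmentation of the silylethoxymethyl enol ether (loss of ethene and formaldehyde); the buffered, acid-free and oxygen-free conditions protect the catechol and avoid cyclisation of the enol onto a prenyl group.

## Compound list

1 | ethyl acetoacetate | CCOC(=O)CC(C)=O | starting material
2 | prenyl bromide | CC(C)=CCBr | starting material
3 | ethyl 7-methyl-3-oxooct-6-enoate | CCOC(=O)CC(=O)CCC=C(C)C | intermediate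
4 | (iodomethyl)trimethylsilane | C[Si](C)(C)CI | starting material
5 | ethyl 7-methyl-3-oxo-2-[(trimethylsilyl)methyl]oct-6-enoate (racemic) | CCOC(=O)C(C[Si](C)(C)C)C(=O)CCC=C(C)C | intermediate
6 | ethyl (2E)-7-methyl-3-(trifluoromethylsulfonyloxy)-2-[(trimethylsilyl)methyl]octa-2,6-dienoate | CCOC(=O)/C(C[Si](C)(C)C)=C(\OS(=O)(=O)C(F)(F)F)CCC=C(C)C | intermediate
7 | ethyl (2Z)-3,7-dimethyl-2-[(trimethylsilyl)methyl]octa-2,6-dienoate | CCOC(=O)/C(C[Si](C)(C)C)=C(\C)CCC=C(C)C | intermediate
8 | (2Z)-3,7-dimethyl-2-[(trimethylsilyl)methyl]octa-2,6-dien-1-ol | OC/C(C[Si](C)(C)C)=C(\C)CCC=C(C)C | intermediate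
9 | phloroglucinol | Oc1cc(O)cc(O)c1 | starting material
10 | 1,3,5-tris(methoxymethoxy)benzene | COCOc1cc(OCOC)cc(OCOC)c1 | intermediate
11 | 3,4-dihydroxybenzoic acid | OC(=O)c1ccc(O)c(O)c1 | starting material
12 | tert-butyldimethylsilyl 3,4-bis(tert-butyldimethylsilyloxy)benzoate | CC(C)(C)[Si](C)(C)OC(=O)c1ccc(O[Si](C)(C)C(C)(C)C)c(O[Si](C)(C)C(C)(C)C)c1 | intermediate
13 | 3,4-bis(tert-butyldimethylsilyloxy)benzoyl chloride | ClC(=O)c1ccc(O[Si](C)(C)C(C)(C)C)c(O[Si](C)(C)C(C)(C)C)c1 | intermediate
14 | 2,4,6-tris(methoxymethoxy)phenyllithium | [Li]c1c(OCOC)cc(OCOC)cc1OCOC | intermediate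
15 | [3,4-bis(tert-butyldimethylsilyloxy)phenyl][2,4,6-tris(methoxymethoxy)phenyl]methanone | COCOc1cc(OCOC)c(C(=O)c2ccc(O[Si](C)(C)C(C)(C)C)c(O[Si](C)(C)C(C)(C)C)c2)c(OCOC)c1 | intermediate
16 | [3,4-bis(tert-butyldimethylsilyloxy)phenyl](2,4,6-trihydroxyphenyl)methanone | Oc1cc(O)c(C(=O)c2ccc(O[Si](C)(C)C(C)(C)C)c(O[Si](C)(C)C(C)(C)C)c2)c(O)c1 | intermediate
17 | [3,4-bis(tert-butyldimethylsilyloxy)phenyl][2,4,6-trihydroxy-3-(3-methylbut-2-enyl)phenyl]methanone (mono-C-prenylated ketone) | CC(C)=CCc1c(O)cc(O)c(C(=O)c2ccc(O[Si](C)(C)C(C)(C)C)c(O[Si](C)(C)C(C)(C)C)c2)c1O | intermediate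
18 | [3,4-bis(tert-butyldimethylsilyloxy)phenyl][2,4,6-trihydroxy-3,5-bis(3-methylbut-2-enyl)phenyl]methanone | CC(C)=CCc1c(O)c(CC=C(C)C)c(O)c(C(=O)c2ccc(O[Si](C)(C)C(C)(C)C)c(O[Si](C)(C)C(C)(C)C)c2)c1O | intermediate
19 | O9 allyl ether of 18 with the (2Z)-3,7-dimethyl-2-[(trimethylsilyl)methyl]octa-2,6-dienyl group | CC(C)=CCc1c(OC/C(C[Si](C)(C)C)=C(\C)CCC=C(C)C)c(CC=C(C)C)c(O)c(C(=O)c2ccc(O[Si](C)(C)C(C)(C)C)c(O[Si](C)(C)C(C)(C)C)c2)c1O | intermediate
20 | racemic dearomatised Claisen product (both enantiomers, relative configuration of 21) | CC(C)=CCC[C@](C)(C(=C)C[Si](C)(C)C)[C@@]1(CC=C(C)C)C(=O)C(CC=C(C)C)=C(O)C(C(=O)c2ccc(O[Si](C)(C)C(C)(C)C)c(O[Si](C)(C)C(C)(C)C)c2)=C1O.CC(C)=CCC[C@@](C)(C(=C)C[Si](C)(C)C)[C@]1(CC=C(C)C)C(=O)C(CC=C(C)C)=C(O)C(C(=O)c2ccc(O[Si](C)(C)C(C)(C)C)c(O[Si](C)(C)C(C)(C)C)c2)=C1O | intermediate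
21 | key-step precursor, single enantiomer of 20 (C1 and C8 as in 27) | CC(C)=CCC[C@](C)(C(=C)C[Si](C)(C)C)[C@@]1(CC=C(C)C)C(=O)C(CC=C(C)C)=C(O)C(C(=O)c2ccc(O[Si](C)(C)C(C)(C)C)c(O[Si](C)(C)C(C)(C)C)c2)=C1O | intermediate
22 | (1S,5S,8R)-3-[3,4-bis(tert-butyldimethylsilyloxy)benzoyl]-4-hydroxy-8-methyl-7-methylidene-1,5-bis(3-methylbut-2-enyl)-8-(4-methylpent-3-enyl)bicyclo[3.3.1]non-3-ene-2,9-dione | CC(C)=CCC[C@]1(C)C(=C)C[C@]2(CC=C(C)C)C(=O)[C@@]1(CC=C(C)C)C(=O)C(C(=O)c3ccc(O[Si](C)(C)C(C)(C)C)c(O[Si](C)(C)C(C)(C)C)c3)=C2O | intermediate
23 | O4 [2-(trimethylsilyl)ethoxy]methyl ether of 22 | CC(C)=CCC[C@]1(C)C(=C)C[C@]2(CC=C(C)C)C(=O)[C@@]1(CC=C(C)C)C(=O)C(C(=O)c3ccc(O[Si](C)(C)C(C)(C)C)c(O[Si](C)(C)C(C)(C)C)c3)=C2OCOCC[Si](C)(C)C | intermediate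
24 | 1-bromo-2-methylpropene | CC(C)=CBr | starting material
25 | 7-endo-[(9-borabicyclo[3.3.1]nonan-9-yl)methyl] adduct of 23 | CC(C)=CCC[C@]1(C)[C@@H](CB3C4CCCC3CCC4)C[C@]2(CC=C(C)C)C(=O)[C@@]1(CC=C(C)C)C(=O)C(C(=O)c5ccc(O[Si](C)(C)C(C)(C)C)c(O[Si](C)(C)C(C)(C)C)c5)=C2OCOCC[Si](C)(C)C | intermediate
26 | fully protected target (7-endo prenyl) | CC(C)=CCC[C@]1(C)[C@@H](CC=C(C)C)C[C@]2(CC=C(C)C)C(=O)[C@@]1(CC=C(C)C)C(=O)C(C(=O)c3ccc(O[Si](C)(C)C(C)(C)C)c(O[Si](C)(C)C(C)(C)C)c3)=C2OCOCC[Si](C)(C)C | intermediate
27 | (1S,5S,7S,8R)-3-(3,4-dihydroxybenzoyl)-4-hydroxy-8-methyl-1,5,7-tris(3-methylbut-2-enyl)-8-(4-methylpent-3-enyl)bicyclo[3.3.1]non-3-ene-2,9-dione | CC(C)=CCC[C@]1(C)[C@@H](CC=C(C)C)C[C@]2(CC=C(C)C)C(=O)[C@@]1(CC=C(C)C)C(=O)C(C(=O)c1ccc(O)c(O)c1)=C2O | target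

## Step count and least certain steps

Total: 18 steps. Longest linear sequence: 12 steps (11 → 12 → 13 → 15 → 16 → 18 → 19 → 20 → 21 → 22 → 23 → 26 → 27; the branch from 1 is equally long). Half of the material is lost at the resolution in step 14.

**Step 15 (key step).**
- What may go wrong: the C5 radical may partition between 6-endo addition to the allylsilane and 5-exo addition to the C1 prenyl alkene, a mode such radicals are known to follow when no better acceptor is present. The 1,5-diene of 21 may undergo Cope rearrangement of the allyl unit from C1 to C5 before it is oxidised. The product enolate may be oxidised further once the charge passed exceeds two electrons per molecule.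
- Fallback: a two-electron, palladium-mediated closure that sets out from 21 and returns at 22. Divalent palladium, as PdCl2(MeCN)2 in THF at 0 °C, exchanges with the allylsilane to give the η3-allylpalladium chloride F1. PPh3 and K2CO3 then trigger attack of the C5 enolate on a terminal carbon of the allyl ligand, both termini giving the same product, and zerovalent palladium is released. Only the allylsilane can enter this pathway, so the prenyl groups cannot compete.

**Step 13.**
- What may go wrong: the product joins two quaternary carbons and is a higher-energy isomer. Onward Cope rearrangement to the linear C-allyl isomer, return to the ether, or a boat transition state (giving the C8 epimer) may erode it. Isomerically impure 8 would have the same effect.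

**Step 17.**
- What may go wrong: the axial C8 chain may lower the exo-face preference of the hydroboration, the borane may reduce a carbonyl group slowly, transmetalation of the β-branched alkylborane may be sluggish, and aqueous base may partly cleave the aryl silyl ethers.
- Fallback: sets out from 23 through 25 and returns at 26. Oxidative work-up of 25 (NaBO3·4H2O) gives the primary alcohol F2. Iodination (I2, PPh3, imidazole) gives the iodide F3. Zinc insertion (Zn dust, LiCl, THF) gives the alkylzinc iodide F4, which is coupled with 24 under Negishi conditions (Pd(OAc)2 with a biaryl phosphine) without aqueous base.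

**Step 11.**
- What may go wrong: the alkylation may stall at the monoprenyl stage 17 or run on to geminal or triple C-alkylation; O-alkylation and desilylation by the amidine base may add to a mixture that is hard to separate.
- Fallback: sets out from 10 and returns at 18. Lithiation of 10 (n-BuLi) and alkylation with 2 gives the monoprenyl arene F5. A second lithiation and alkylation gives the diprenyl arene F6. Lithiation of the last free position and acylation with 13 gives the ketone F7. Removal of the three acetal groups as in step 10 gives 18, with each prenyl group placed by directed metalation instead of phenoxide alkylation.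

## Further compounds

F1 | step 15 | η3-allylpalladium chloride from 21 (drawn as the η1 form) | CC(C)=CCC[C@](C)(C(=C)C[Pd]Cl)[C@@]1(CC=C(C)C)C(=O)C(CC=C(C)C)=C(O)C(C(=O)c2ccc(O[Si](C)(C)C(C)(C)C)c(O[Si](C)(C)C(C)(C)C)c2)=C1O
F2 | step 17 | 7-endo-hydroxymethyl analogue of 26 | CC(C)=CCC[C@]1(C)[C@@H](CO)C[C@]2(CC=C(C)C)C(=O)[C@@]1(CC=C(C)C)C(=O)C(C(=O)c3ccc(O[Si](C)(C)C(C)(C)C)c(O[Si](C)(C)C(C)(C)C)c3)=C2OCOCC[Si](C)(C)C
F3 | step 17 | 7-endo-iodomethyl analogue of 26 | CC(C)=CCC[C@]1(C)[C@@H](CI)C[C@]2(CC=C(C)C)C(=O)[C@@]1(CC=C(C)C)C(=O)C(C(=O)c3ccc(O[Si](C)(C)C(C)(C)C)c(O[Si](C)(C)C(C)(C)C)c3)=C2OCOCC[Si](C)(C)C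
F4 | step 17 | 7-endo-(iodozinciomethyl) analogue of 26 | CC(C)=CCC[C@]1(C)[C@@H](C[Zn]I)C[C@]2(CC=C(C)C)C(=O)[C@@]1(CC=C(C)C)C(=O)C(C(=O)c3ccc(O[Si](C)(C)C(C)(C)C)c(O[Si](C)(C)C(C)(C)C)c3)=C2OCOCC[Si](C)(C)C
F5 | step 11 | 1,3,5-tris(methoxymethoxy)-2-(3-methylbut-2-enyl)benzene | COCOc1cc(OCOC)c(CC=C(C)C)c(OCOC)c1
F6 | step 11 | 1,3,5-tris(methoxymethoxy)-2,4-bis(3-methylbut-2-enyl)benzene | COCOc1cc(OCOC)c(CC=C(C)C)c(OCOC)c1CC=C(C)C
F7 | step 11 | [3,4-bis(tert-butyldimethylsilyloxy)phenyl][2,4,6-tris(methoxymethoxy)-3,5-bis(3-methylbut-2-enyl)phenyl]methanone | COCOc1c(CC=C(C)C)c(OCOC)c(CC=C(C)C)c(OCOC)c1C(=O)c1ccc(O[Si](C)(C)C(C)(C)C)c(O[Si](C)(C)C(C)(C)C)c1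
A1 | alternative 1 | methyl 2-ethenyl-2-methyl-3-(3-methylbut-2-enyl)-6-oxo-1-(phenylsulfanyl)cyclohexane-1-carboxylate | C=C[C@]1(C)[C@@H](CC=C(C)C)CCC(=O)[C@@]1(Sc2ccccc2)C(=O)OC
A2 | alternative 2 | 4-ethoxy-8-methyl-1,5,7-tris(3-methylbut-2-enyl)-8-(4-methylpent-3-enyl)bicyclo[3.3.1]non-3-ene-2,9-dione | CC(C)=CCC[C@]1(C)[C@@H](CC=C(C)C)C[C@]2(CC=C(C)C)C(=O)[C@@]1(CC=C(C)C)C(=O)C=C2OCC
A3 | alternative 3 | [(2E)-2-formyl-3,7-dimethylocta-2,6-dienyl] acetate (acetoxymethyl geranial) | CC(C)=CCC/C(C)=C(/C=O)COC(C)=O
A4 | alternative 3 | 7-endo-formyl bicyclic core with the silylated aroyl group | CC(C)=CCC[C@]1(C)[C@@H](C=O)C[C@]2(CC=C(C)C)C(=O)[C@@]1(CC=C(C)C)C(=O)C(C(=O)c3ccc(O[Si](C)(C)C(C)(C)C)c(O[Si](C)(C)C(C)(C)C)c3)=C2O
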